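**Retrosynthetic overview**

- The enal, the free hydroxyls and the acetate come last. The triene is made by Horner–Wadsworth–Emmons opening of a butenolide lactol with a myrcene-type allylic phosphonate; the butenolide is attached to the α-carbon of a spirocyclic cyclopentanone.
- The cyclohexane is made in one flask from ketone 4 and bromide 9. The CH2–C(OH)Me bond comes from organocerium 1,2-addition to an acetyl group; the C(=)–CH bond comes from Pd-catalysed γ-alkenylation of a but-2-enoate dienolate.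
- Enabling feature: the quaternary (later spiro) carbon of the cyclopentane ring carries the acetyl carbonyl carbon and the γ-CH2 of the but-2-enoate arm 1,3 to each other. This electrophile / latent vinylogous nucleophile pair matches the CH2MgBr and C(Cl)= ends of a three-carbon unit that already holds the tetrasubstituted alkene.
- Ring order: cyclopentane bought (2-acetylcyclopentanone, quaternary centre by asymmetric alkylation), then the cyclohexane in the key step. All other stereocentres are relayed from the quaternary centre.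

Key step: step 6

Remark: names use carbocyclic spiro[4.5]decane locants (C1 oxygenated carbon of the five-membered ring, C2 its side-chain-bearing neighbour, C5 spiro carbon, C6 methylcarbinol carbon, C9 alkylidene carbon, C10 CH carrying the three-carbon chain); in step 1 the cinchona catalyst antipode that gives the (R)-ketone is assumed.

**Route**

Step 1
Reactants: 1 2-acetylcyclopentan-1-one; 2 methyl (2E)-4-bromobut-2-enoate
Product: 3 methyl (2E)-4-[(1R)-1-acetyl-2-oxocyclopentyl]but-2-enoate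
Conditions: N-(9-anthracenylmethyl)cinchoninium bromide (10 mol%), Cs2CO3, toluene, −20 °C
Reagents that add atoms: none
Why: Asymmetric phase-transfer C-alkylation (SN2) of the prochiral 1,3-diketone enolate, in which the chiral ammonium cation shields one enolate face and sets the quaternary (R)-centre while the mild carbonate base does not enolise the product.

Step 2
Reactants: 3 methyl (2E)-4-[(1R)-1-acetyl-2-oxocyclopentyl]but-2-enoate
Product: 4 methyl (2E)-4-[(6R)-6-acetyl-1,4-dioxaspiro[4.4]nonan-6-yl]but-2-enoate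
Conditions: Me3SiOCH2CH2OSiMe3, Me3SiOTf (5 mol%), CH2Cl2, −78 → −20 °C
Reagents that add atoms: 1,2-bis(trimethylsilyloxy)ethane, C[Si](C)(C)OCCO[Si](C)(C)C
Why: Noyori ketalisation, expected to be chemoselective for the ring carbonyl because the acetyl carbonyl is an acyclic, pinacolone-like ketone that reacts far more slowly.

Step 3
Reactants: 5 tert-butyl(diphenyl)(prop-2-yn-1-yloxy)silane; 6 oxirane
Product: 7 5-[(tert-butyldiphenylsilyl)oxy]pent-3-yn-1-ol
Conditions: n-BuLi, THF, −78 °C; BF3·OEt2, then 6, −78 °C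
Reagents that add atoms: none
Why: Yamaguchi alkynylation, in which the lithium acetylide opens BF3-activated oxirane to give the homopropargylic alcohol.

Step 4
Reactants: 7 5-[(tert-butyldiphenylsilyl)oxy]pent-3-yn-1-ol
Product: 8 (3E)-5-[(tert-butyldiphenylsilyl)oxy]-3-chloro-4-methylpent-3-en-1-ol
Conditions: MeMgBr (4 equiv), Fe(acac)3 (10 mol%), THF, −40 → 0 °C; then N-chlorosuccinimide, −78 → 0 °C
Reagents that add atoms: methylmagnesium bromide, C[Mg]Br; N-chlorosuccinimide, O=C1CCC(=O)N1Cl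
Why: Alkoxide-directed iron-catalysed syn-carbomagnesiation of the homopropargylic alcohol puts methyl on the distal and magnesium on the proximal alkyne carbon (five-membered chelate), and chlorination of the alkenylmagnesium with retention fixes the tetrasubstituted (E)-alkene with chlorine cis to the new methyl group.

Step 5
Reactants: 8 (3E)-5-[(tert-butyldiphenylsilyl)oxy]-3-chloro-4-methylpent-3-en-1-ol
Product: 9 {[(2E)-5-bromo-3-chloro-2-methylpent-2-en-1-yl]oxy}(tert-butyl)diphenylsilane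
Conditions: CBr4, PPh3, CH2Cl2, 0 °C
Reagents that add atoms: tetrabromomethane, BrC(Br)(Br)Br
Why: Appel bromination of the primary alcohol (SN2 on the alkoxyphosphonium salt), which leaves the alkenyl chloride and the silyl ether untouched.

Step 6
Reactants: 4 methyl (2E)-4-[(6R)-6-acetyl-1,4-dioxaspiro[4.4]nonan-6-yl]but-2-enoate; 9 {[(2E)-5-bromo-3-chloro-2-methylpent-2-en-1-yl]oxy}(tert-butyl)diphenylsilane
Product: 12 methyl (2E)-3-[(5R,6S,9E,10R)-9-{1-[(tert-butyldiphenylsilyl)oxy]propan-2-ylidene}-1,1-(ethylenedioxy)-6-hydroxy-6-methylspiro[4.5]decan-10-yl]prop-2-enoate, via Grignard reagent 10 (not isolated), via bromomagnesium alkoxide 11 (not isolated)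
Conditions: 9, Mg, THF, 25 °C; CeCl3, −78 °C, then 4, −78 → −40 °C; then KN(SiMe3)2, Pd2(dba)3 (5 mol%), P(tBu)3 (12 mol%), toluene, 65 °C, same flask
Reagents that add atoms: none
Why: Proposed new method: bromide 9 is turned into Grignard reagent 10 (the alkenyl chloride is inert to magnesium), transmetallated to cerium and added 1,2 to the acetyl group of 4; KN(SiMe3)2 then deprotonates the γ-CH2 of the but-2-enoate arm, zerovalent palladium inserts into the C–Cl bond, and reductive elimination from the alkenylpalladium dienolate forges the ring C–C bond with retention of the alkene geometry. The closest known reaction types are the CeCl3-promoted Grignard addition to enolisable ketones, the Pd-catalysed intramolecular alkenylation of enolates with alkenyl halides and the Pd-catalysed γ-arylation of dienolates; the one-flask union and the intramolecular vinylogous alkenylation have no direct precedent. The six-membered ring closes in a 6-exo sense at the γ-carbon, because coupling at the α-carbon would need an eight-membered ring. The carbinol centre C6 is set by chelation control: the metal bridges the acetyl oxygen and the ketal oxygen syn to it, and the nucleophile enters from the open face away from the five-membered ring, which places the new oxygen cis to the ketal carbon on the later cyclohexane. The centre C10 is set in the ring closure, where the alkoxide and the dienolate oxygen share a counter-ion so that the enoate arm is held on the alkoxide face, cis to the hydroxyl group. The step needs attack on the ketone in the presence of the enoate (organocerium at −78 °C) and C- rather than O-coupling (magnesium-bound alkoxide, soft dienolate).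

Step 7
Reactants: 12 methyl (2E)-3-[(5R,6S,9E,10R)-9-{1-[(tert-butyldiphenylsilyl)oxy]propan-2-ylidene}-1,1-(ethylenedioxy)-6-hydroxy-6-methylspiro[4.5]decan-10-yl]prop-2-enoate
Product: 13 methyl 3-[(5R,6S,9E,10R)-9-{1-[(tert-butyldiphenylsilyl)oxy]propan-2-ylidene}-1,1-(ethylenedioxy)-6-hydroxy-6-methylspiro[4.5]decan-10-yl]propanoate
Conditions: H2 (1 atm), RhCl(PPh3)3 (5 mol%), benzene/EtOH, 25 °C
Reagents that add atoms: none
Why: Homogeneous hydrogenation with RhCl(PPh3)3 reduces the disubstituted enoate C=C bond and leaves the tetrasubstituted alkene alone.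

Step 8
Reactants: 13 methyl 3-[(5R,6S,9E,10R)-9-{1-[(tert-butyldiphenylsilyl)oxy]propan-2-ylidene}-1,1-(ethylenedioxy)-6-hydroxy-6-methylspiro[4.5]decan-10-yl]propanoate
Product: 14 3-[(5R,6S,9E,10R)-9-{1-[(tert-butyldiphenylsilyl)oxy]propan-2-ylidene}-1,1-(ethylenedioxy)-6-hydroxy-6-methylspiro[4.5]decan-10-yl]propan-1-ol
Conditions: LiAlH4, THF, 0 °C
Reagents that add atoms: none
Why: Hydride reduction of the methyl ester to the primary alcohol, with the tertiary alcohol carried through as its alkoxide.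

Step 9
Reactants: 14 3-[(5R,6S,9E,10R)-9-{1-[(tert-butyldiphenylsilyl)oxy]propan-2-ylidene}-1,1-(ethylenedioxy)-6-hydroxy-6-methylspiro[4.5]decan-10-yl]propan-1-ol
Product: 15 (5R,6S,9E,10R)-10-{3-[(tert-butyldiphenylsilyl)oxy]propyl}-9-{1-[(tert-butyldiphenylsilyl)oxy]propan-2-ylidene}-1,1-(ethylenedioxy)-6-methylspiro[4.5]decan-6-ol
Conditions: tBuPh2SiCl, imidazole, DMF, 0 → 25 °C
Reagents that add atoms: tert-butyl(chloro)diphenylsilane, CC(C)(C)[Si](Cl)(c1ccccc1)c1ccccc1
Why: Silylation of the primary alcohol, selective over the hindered tertiary alcohol.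

Step 10
Reactants: 15 (5R,6S,9E,10R)-10-{3-[(tert-butyldiphenylsilyl)oxy]propyl}-9-{1-[(tert-butyldiphenylsilyl)oxy]propan-2-ylidene}-1,1-(ethylenedioxy)-6-methylspiro[4.5]decan-6-ol
Product: 16 (5R,6S,9E,10R)-10-{3-[(tert-butyldiphenylsilyl)oxy]propyl}-9-{1-[(tert-butyldiphenylsilyl)oxy]propan-2-ylidene}-6-hydroxy-6-methylspiro[4.5]decan-1-one
Conditions: pyridinium p-toluenesulfonate, acetone/H2O (10:1), 55 °C
Reagents that add atoms: water, O
Why: Acid-catalysed ketal hydrolysis, after which the β-hydroxy ketone cannot dehydrate because its α-carbon is quaternary.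

Step 11
Reactants: 17 2-methylprop-2-en-1-ol; 18 1-bromo-3-methylbut-2-ene
Product: 19 6-methyl-2-methylidenehept-5-en-1-ol
Conditions: n-BuLi (2.2 equiv), TMEDA, Et2O/hexane, 0 → 25 °C; then 18, −78 → 0 °C
Reagents that add atoms: none
Why: Alkylation of the O,C-dilithio derivative of methallyl alcohol (alkoxide-directed allylic metalation) at the primary carbon of prenyl bromide (SN2).

Step 12
Reactants: 19 6-methyl-2-methylidenehept-5-en-1-ol
Product: 20 2-(bromomethyl)-6-methylhepta-1,5-diene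
Conditions: CBr4, PPh3, CH2Cl2, 0 °C
Reagents that add atoms: tetrabromomethane, BrC(Br)(Br)Br
Why: Appel bromination of the allylic alcohol.

Step 13
Reactants: 20 2-(bromomethyl)-6-methylhepta-1,5-diene
Product: 21 diethyl (6-methyl-2-methylidenehept-5-en-1-yl)phosphonate
Conditions: P(OEt)3, neat, 120 °C
Reagents that add atoms: triethyl phosphite, CCOP(OCC)OCC
Why: Michaelis–Arbuzov reaction of the allylic bromide.

Step 14
Reactants: 16 (5R,6S,9E,10R)-10-{3-[(tert-butyldiphenylsilyl)oxy]propyl}-9-{1-[(tert-butyldiphenylsilyl)oxy]propan-2-ylidene}-6-hydroxy-6-methylspiro[4.5]decan-1-one; 22 4-bromofuran-2(5H)-one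
Product: 24 4-[(5R,6S,9E,10R)-10-{3-[(tert-butyldiphenylsilyl)oxy]propyl}-9-{1-[(tert-butyldiphenylsilyl)oxy]propan-2-ylidene}-6-hydroxy-6-methyl-1-oxospiro[4.5]decan-2-yl]furan-2(5H)-one (C2 epimers), via bis(trimethylsilyl) enol ether 23 (not isolated)
Conditions: Me3SiOTf (2.5 equiv), Et3N, CH2Cl2, 0 °C; then 22, Pd2(dba)3 (3 mol%), P(tBu)3, ZnF2 (0.6 equiv), DMF, 70 °C; 1 M HCl work-up
Reagents that add atoms: none
Why: Regiospecific silyl enol ether formation (the other α-carbon is quaternary, and the tertiary alcohol is masked at the same time so that no retro-aldol cleavage can occur) followed by Pd-catalysed α-alkenylation of the silyl enol ether with the β-bromobutenolide under fluoride activation (Kuwajima–Urabe/Hartwig type), which leaves the new C2 centre epimerisable.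

Step 15
Reactants: 24 4-[(5R,6S,9E,10R)-10-{3-[(tert-butyldiphenylsilyl)oxy]propyl}-9-{1-[(tert-butyldiphenylsilyl)oxy]propan-2-ylidene}-6-hydroxy-6-methyl-1-oxospiro[4.5]decan-2-yl]furan-2(5H)-one (C2 epimers)
Product: 25 4-[(1R,2S,5S,6S,9E,10R)-10-{3-[(tert-butyldiphenylsilyl)oxy]propyl}-9-{1-[(tert-butyldiphenylsilyl)oxy]propan-2-ylidene}-1,6-dihydroxy-6-methylspiro[4.5]decan-2-yl]furan-2(5H)-one
Conditions: Me4NBH(OAc)3, MeCN/AcOH, −20 °C
Reagents that add atoms: none
Why: Hydroxyl-directed reduction (Evans–Saksena) in which the C6 hydroxyl delivers hydride to C1 from its own face, and because the C2 epimers interconvert through the enol in acetic acid while the epimer with the butenolide anti to the delivery face should react faster, the mixture should be funnelled to the 1,2-cis (1R,2S) diol.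

Step 16
Reactants: 25 4-[(1R,2S,5S,6S,9E,10R)-10-{3-[(tert-butyldiphenylsilyl)oxy]propyl}-9-{1-[(tert-butyldiphenylsilyl)oxy]propan-2-ylidene}-1,6-dihydroxy-6-methylspiro[4.5]decan-2-yl]furan-2(5H)-one; 21 diethyl (6-methyl-2-methylidenehept-5-en-1-yl)phosphonate
Product: 27 (1R,2S,5S,6S,9E,10R)-10-{3-[(tert-butyldiphenylsilyl)oxy]propyl}-9-{1-[(tert-butyldiphenylsilyl)oxy]propan-2-ylidene}-2-[(2Z,4E)-1-hydroxy-10-methyl-6-methylideneundeca-2,4,9-trien-2-yl]-6-methylspiro[4.5]decane-1,6-diol, via lactol 26 (not isolated)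
Conditions: iBu2AlH (3.2 equiv), CH2Cl2, −78 °C; then lithiated 21 (n-BuLi, THF), −78 → 0 °C
Reagents that add atoms: none
Why: Partial reduction of the lactone to the lactol aluminate and in situ Horner–Wadsworth–Emmons olefination of the ring-opened γ-oxido (Z)-enal with the lithiated allylic phosphonate, in which the butenolide ring has already fixed the (Z)-trisubstituted alkene and the phosphonate olefination should give the new disubstituted (E)-alkene.

Step 17
Reactants: 27 (1R,2S,5S,6S,9E,10R)-10-{3-[(tert-butyldiphenylsilyl)oxy]propyl}-9-{1-[(tert-butyldiphenylsilyl)oxy]propan-2-ylidene}-2-[(2Z,4E)-1-hydroxy-10-methyl-6-methylideneundeca-2,4,9-trien-2-yl]-6-methylspiro[4.5]decane-1,6-diol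
Product: 28 (2Z,4E)-2-[(1R,2S,5S,6S,9E,10R)-10-{3-[(tert-butyldiphenylsilyl)oxy]propyl}-9-{1-[(tert-butyldiphenylsilyl)oxy]propan-2-ylidene}-1,6-dihydroxy-6-methylspiro[4.5]decan-2-yl]-10-methyl-6-methylideneundeca-2,4,9-trien-1-yl acetate
Conditions: Ac2O (1.1 equiv), pyridine, CH2Cl2, −20 °C
Reagents that add atoms: acetic anhydride, CC(=O)OC(C)=O
Why: Acylation of the primary allylic alcohol, selective over the neopentyl-type secondary and the tertiary alcohol.

Step 18
Reactants: 28 (2Z,4E)-2-[(1R,2S,5S,6S,9E,10R)-10-{3-[(tert-butyldiphenylsilyl)oxy]propyl}-9-{1-[(tert-butyldiphenylsilyl)oxy]propan-2-ylidene}-1,6-dihydroxy-6-methylspiro[4.5]decan-2-yl]-10-methyl-6-methylideneundeca-2,4,9-trien-1-yl acetate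
Product: 29 (2Z,4E)-2-[(1R,2S,5S,6S,9E,10R)-1,6-dihydroxy-10-(3-hydroxypropyl)-9-(1-hydroxypropan-2-ylidene)-6-methylspiro[4.5]decan-2-yl]-10-methyl-6-methylideneundeca-2,4,9-trien-1-yl acetate
Conditions: Bu4NF, AcOH (1:1), THF, 0 → 25 °C
Reagents that add atoms: none
Why: Fluoride-mediated cleavage of both silyl ethers, buffered with acetic acid so that the acetate neither migrates nor hydrolyses.

Step 19
Reactants: 29 (2Z,4E)-2-[(1R,2S,5S,6S,9E,10R)-1,6-dihydroxy-10-(3-hydroxypropyl)-9-(1-hydroxypropan-2-ylidene)-6-methylspiro[4.5]decan-2-yl]-10-methyl-6-methylideneundeca-2,4,9-trien-1-yl acetate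
Product: 30 (2Z,4E)-2-[(1R,2S,5S,6S,9E,10R)-1,6-dihydroxy-10-(3-hydroxypropyl)-6-methyl-9-(1-oxopropan-2-ylidene)spiro[4.5]decan-2-yl]-10-methyl-6-methylideneundeca-2,4,9-trien-1-yl acetate (CNP0204268.1)
Conditions: MnO2 (activated, excess), CH2Cl2, 25 °C
Reagents that add atoms: none
Why: MnO2 oxidises only the allylic primary alcohol, giving the tetrasubstituted enal without touching the saturated primary and secondary alcohols.

**Compound list**

1 | 2-acetylcyclopentan-1-one | CC(=O)C1CCCC1=O | starting material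
2 | methyl (2E)-4-bromobut-2-enoate | COC(=O)/C=C/CBr | starting material
3 | methyl (2E)-4-[(1R)-1-acetyl-2-oxocyclopentyl]but-2-enoate | C1CC[C@](C(C)=O)(C/C=C/C(=O)OC)C1=O | intermediate
4 | methyl (2E)-4-[(6R)-6-acetyl-1,4-dioxaspiro[4.4]nonan-6-yl]but-2-enoate | C1CC[C@](C(C)=O)(C/C=C/C(=O)OC)C12OCCO2 | intermediate
5 | tert-butyl(diphenyl)(prop-2-yn-1-yloxy)silane | C#CCO[Si](c1ccccc1)(c1ccccc1)C(C)(C)C | starting material
6 | oxirane | C1CO1 | starting material
7 | 5-[(tert-butyldiphenylsilyl)oxy]pent-3-yn-1-ol | OCCC#CCO[Si](c1ccccc1)(c1ccccc1)C(C)(C)C | intermediate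
8 | (3E)-5-[(tert-butyldiphenylsilyl)oxy]-3-chloro-4-methylpent-3-en-1-ol | OCC/C(Cl)=C(/C)CO[Si](c1ccccc1)(c1ccccc1)C(C)(C)C | intermediate
9 | {[(2E)-5-bromo-3-chloro-2-methylpent-2-en-1-yl]oxy}(tert-butyl)diphenylsilane | BrCC/C(Cl)=C(/C)CO[Si](c1ccccc1)(c1ccccc1)C(C)(C)C | intermediate
10 | {(3E)-5-[(tert-butyldiphenylsilyl)oxy]-3-chloro-4-methylpent-3-en-1-yl}magnesium bromide | Br[Mg]CC/C(Cl)=C(/C)CO[Si](c1ccccc1)(c1ccccc1)C(C)(C)C | intermediate (not isolated)
11 | bromomagnesium alkoxide from 1,2-addition of 10 to 4 (R at the ring carbon, S at the new carbinol carbon) | C1CC[C@]([C@@](C)(O[Mg]Br)CC/C(Cl)=C(/C)CO[Si](c3ccccc3)(c3ccccc3)C(C)(C)C)(C/C=C/C(=O)OC)C12OCCO2 | intermediate (not isolated)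
12 | methyl (2E)-3-[(5R,6S,9E,10R)-9-{1-[(tert-butyldiphenylsilyl)oxy]propan-2-ylidene}-1,1-(ethylenedioxy)-6-hydroxy-6-methylspiro[4.5]decan-10-yl]prop-2-enoate | C1CC[C@]2([C@H](/C=C/C(=O)OC)/C(=C(\C)CO[Si](c3ccccc3)(c3ccccc3)C(C)(C)C)CC[C@]2(C)O)C14OCCO4 | intermediate
13 | methyl 3-[(5R,6S,9E,10R)-9-{1-[(tert-butyldiphenylsilyl)oxy]propan-2-ylidene}-1,1-(ethylenedioxy)-6-hydroxy-6-methylspiro[4.5]decan-10-yl]propanoate | C1CC[C@]2([C@H](CCC(=O)OC)/C(=C(\C)CO[Si](c3ccccc3)(c3ccccc3)C(C)(C)C)CC[C@]2(C)O)C14OCCO4 | intermediate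
14 | 3-[(5R,6S,9E,10R)-9-{1-[(tert-butyldiphenylsilyl)oxy]propan-2-ylidene}-1,1-(ethylenedioxy)-6-hydroxy-6-methylspiro[4.5]decan-10-yl]propan-1-ol | C1CC[C@]2([C@H](CCCO)/C(=C(\C)CO[Si](c3ccccc3)(c3ccccc3)C(C)(C)C)CC[C@]2(C)O)C14OCCO4 | intermediate
15 | (5R,6S,9E,10R)-10-{3-[(tert-butyldiphenylsilyl)oxy]propyl}-9-{1-[(tert-butyldiphenylsilyl)oxy]propan-2-ylidene}-1,1-(ethylenedioxy)-6-methylspiro[4.5]decan-6-ol | C1CC[C@]2([C@H](CCCO[Si](c3ccccc3)(c3ccccc3)C(C)(C)C)/C(=C(\C)CO[Si](c3ccccc3)(c3ccccc3)C(C)(C)C)CC[C@]2(C)O)C14OCCO4 | intermediate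
16 | (5R,6S,9E,10R)-10-{3-[(tert-butyldiphenylsilyl)oxy]propyl}-9-{1-[(tert-butyldiphenylsilyl)oxy]propan-2-ylidene}-6-hydroxy-6-methylspiro[4.5]decan-1-one | C1CC[C@]2([C@H](CCCO[Si](c3ccccc3)(c3ccccc3)C(C)(C)C)/C(=C(\C)CO[Si](c3ccccc3)(c3ccccc3)C(C)(C)C)CC[C@]2(C)O)C1=O | intermediate
17 | 2-methylprop-2-en-1-ol | C=C(C)CO | starting material
18 | 1-bromo-3-methylbut-2-ene | CC(C)=CCBr | starting material
19 | 6-methyl-2-methylidenehept-5-en-1-ol | C=C(CO)CCC=C(C)C | intermediate
20 | 2-(bromomethyl)-6-methylhepta-1,5-diene | C=C(CBr)CCC=C(C)C | intermediate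
21 | diethyl (6-methyl-2-methylidenehept-5-en-1-yl)phosphonate | CCOP(=O)(OCC)CC(=C)CCC=C(C)C | intermediate
22 | 4-bromofuran-2(5H)-one | O=C1C=C(Br)CO1 | starting material
23 | bis(trimethylsilyl) derivative of 16 (C1 silyl enol ether, C6 silyl ether) | C=1CC[C@]2([C@H](CCCO[Si](c3ccccc3)(c3ccccc3)C(C)(C)C)/C(=C(\C)CO[Si](c3ccccc3)(c3ccccc3)C(C)(C)C)CC[C@]2(C)O[Si](C)(C)C)C=1O[Si](C)(C)C | intermediate (not isolated)
24 | 4-[(5R,6S,9E,10R)-10-{3-[(tert-butyldiphenylsilyl)oxy]propyl}-9-{1-[(tert-butyldiphenylsilyl)oxy]propan-2-ylidene}-6-hydroxy-6-methyl-1-oxospiro[4.5]decan-2-yl]furan-2(5H)-one (C2 epimers) | O=C1C=C(CO1)C1CC[C@]2([C@H](CCCO[Si](c3ccccc3)(c3ccccc3)C(C)(C)C)/C(=C(\C)CO[Si](c3ccccc3)(c3ccccc3)C(C)(C)C)CC[C@]2(C)O)C1=O | intermediate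
25 | 4-[(1R,2S,5S,6S,9E,10R)-10-{3-[(tert-butyldiphenylsilyl)oxy]propyl}-9-{1-[(tert-butyldiphenylsilyl)oxy]propan-2-ylidene}-1,6-dihydroxy-6-methylspiro[4.5]decan-2-yl]furan-2(5H)-one | O=C1C=C(CO1)[C@@H]1CC[C@]2([C@H](CCCO[Si](c3ccccc3)(c3ccccc3)C(C)(C)C)/C(=C(\C)CO[Si](c3ccccc3)(c3ccccc3)C(C)(C)C)CC[C@]2(C)O)[C@@H]1O | intermediate
26 | lactol (2-hydroxy-2,5-dihydrofuran) from 25 | OC1C=C(CO1)[C@@H]1CC[C@]2([C@H](CCCO[Si](c3ccccc3)(c3ccccc3)C(C)(C)C)/C(=C(\C)CO[Si](c3ccccc3)(c3ccccc3)C(C)(C)C)CC[C@]2(C)O)[C@@H]1O | intermediate (not isolated)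
27 | (1R,2S,5S,6S,9E,10R)-10-{3-[(tert-butyldiphenylsilyl)oxy]propyl}-9-{1-[(tert-butyldiphenylsilyl)oxy]propan-2-ylidene}-2-[(2Z,4E)-1-hydroxy-10-methyl-6-methylideneundeca-2,4,9-trien-2-yl]-6-methylspiro[4.5]decane-1,6-diol | C=C(/C=C/C=C(\CO)[C@@H]1CC[C@]2([C@H](CCCO[Si](c3ccccc3)(c3ccccc3)C(C)(C)C)/C(=C(\C)CO[Si](c3ccccc3)(c3ccccc3)C(C)(C)C)CC[C@]2(C)O)[C@@H]1O)CCC=C(C)C | intermediate
28 | (2Z,4E)-2-[(1R,2S,5S,6S,9E,10R)-10-{3-[(tert-butyldiphenylsilyl)oxy]propyl}-9-{1-[(tert-butyldiphenylsilyl)oxy]propan-2-ylidene}-1,6-dihydroxy-6-methylspiro[4.5]decan-2-yl]-10-methyl-6-methylideneundeca-2,4,9-trien-1-yl acetate | C=C(/C=C/C=C(\COC(C)=O)[C@@H]1CC[C@]2([C@H](CCCO[Si](c3ccccc3)(c3ccccc3)C(C)(C)C)/C(=C(\C)CO[Si](c3ccccc3)(c3ccccc3)C(C)(C)C)CC[C@]2(C)O)[C@@H]1O)CCC=C(C)C | intermediate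
29 | (2Z,4E)-2-[(1R,2S,5S,6S,9E,10R)-1,6-dihydroxy-10-(3-hydroxypropyl)-9-(1-hydroxypropan-2-ylidene)-6-methylspiro[4.5]decan-2-yl]-10-methyl-6-methylideneundeca-2,4,9-trien-1-yl acetate | C=C(/C=C/C=C(\COC(C)=O)[C@@H]1CC[C@]2([C@H](CCCO)/C(=C(\C)CO)CC[C@]2(C)O)[C@@H]1O)CCC=C(C)C | intermediate
30 | (2Z,4E)-2-[(1R,2S,5S,6S,9E,10R)-1,6-dihydroxy-10-(3-hydroxypropyl)-6-methyl-9-(1-oxopropan-2-ylidene)spiro[4.5]decan-2-yl]-10-methyl-6-methylideneundeca-2,4,9-trien-1-yl acetate (CNP0204268.1) | C=C(/C=C/C=C(\COC(C)=O)[C@@H]1CC[C@]2([C@H](CCCO)/C(=C(\C)C=O)CC[C@]2(C)O)[C@@H]1O)CCC=C(C)C | target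

**Summary**

Total step count: 19. Longest linear sequence: 14 steps (3, 4, 5, 6, 7, 8, 9, 10, 14, 15, 16, 17, 18, 19), counted from silyl ether 5 and oxirane 6 through bromide 9. The ketone branch (steps 1 and 2) and the phosphonate branch (steps 11, 12 and 13) are shorter and join at steps 6 and 16.

Steps most likely to fail:

1. Step 6 (Proposed new method). What may go wrong: enolisation of the methyl ketone instead of addition; facial leakage in the 1,2-addition; slow oxidative addition into the tetrasubstituted C–Cl bond; O-alkenylation or oxa-Michael closure by the tertiary alkoxide. Fallback with known chemistry, in which the ring is closed at a simple ester enolate and the enoate arm is rebuilt afterwards: it sets out from 1 and comes back at 12. Phase-transfer alkylation of 1 with tert-butyl bromoacetate gives tert-butyl 2-[(1R)-1-acetyl-2-oxocyclopentyl]acetate F1, and ketalisation as in step 2 gives tert-butyl 2-[(6R)-6-acetyl-1,4-dioxaspiro[4.4]nonan-6-yl]acetate F2. CeCl3-mediated addition of Grignard reagent 10, with isolation this time, gives the tertiary alcohol F3. The ring is then closed by the established Pd-catalysed intramolecular α-alkenylation of the ester enolate (LiN(SiMe3)2, Pd2(dba)3, P(tBu)3) to the spirocyclic tert-butyl ester F4. LiAlH4 gives the diol F5, Dess–Martin oxidation of its primary alcohol gives the aldehyde F6, and a Wittig reaction with methyl (triphenylphosphoranylidene)acetate returns to 12.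

2. Step 16. What may go wrong: dehydration of the lactol to a furan; Z-to-E isomerisation of the liberated γ-oxido enal; deprotonation at the allylic C2–H by the phosphonate anion. Fallback, in which the lactone is opened stepwise and the aldehyde is isolated: it sets out from 25 and comes back at 28. Full reduction with iBu2AlH gives the (Z)-enediol F7, and the less hindered allylic hydroxyl is silylated (tBuMe2SiCl, imidazole) to the mono-silyl ether F8. Acetylation of the remaining primary allylic alcohol gives the acetate F9, and the tert-butyldimethylsilyl group is removed with pyridinium p-toluenesulfonate in methanol to give the allylic alcohol F10. MnO2 oxidation gives the (Z)-enal F11, and Horner–Wadsworth–Emmons olefination with lithiated 21 at −78 °C gives 28, so that step 17 is no longer needed.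

3. Step 2. What may go wrong: ketalisation at the acetyl carbonyl or at both carbonyls. Fallback, in which the acetyl group is introduced only after the single ring ketone has been protected: it sets out from 2 and comes back at 4. Phase-transfer alkylation of commercial tert-butyl 2-oxocyclopentane-1-carboxylate F12 with 2 gives the quaternary keto ester F13, whose only ketone is ketalised to the dioxolane F14. The tert-butyl ester is cleaved (Me3SiOTf, 2,6-lutidine, then water) to the acid F15, oxalyl chloride gives the acid chloride F16, and Me2CuLi at −78 °C delivers the methyl ketone 4.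

Further compounds
F1 | step 6 | tert-butyl 2-[(1R)-1-acetyl-2-oxocyclopentyl]acetate | C1CC[C@](C(C)=O)(CC(=O)OC(C)(C)C)C1=O
F2 | step 6 | tert-butyl 2-[(6R)-6-acetyl-1,4-dioxaspiro[4.4]nonan-6-yl]acetate | C1CC[C@](C(C)=O)(CC(=O)OC(C)(C)C)C12OCCO2
F3 | step 6 | tertiary alcohol from addition of 10 to F2 | C1CC[C@]([C@@](C)(O)CC/C(Cl)=C(/C)CO[Si](c3ccccc3)(c3ccccc3)C(C)(C)C)(CC(=O)OC(C)(C)C)C12OCCO2
F4 | step 6 | tert-butyl (5R,6S,9E,10R)-9-{1-[(tert-butyldiphenylsilyl)oxy]propan-2-ylidene}-1,1-(ethylenedioxy)-6-hydroxy-6-methylspiro[4.5]decane-10-carboxylate | C1CC[C@]2([C@H](C(=O)OC(C)(C)C)/C(=C(\C)CO[Si](c3ccccc3)(c3ccccc3)C(C)(C)C)CC[C@]2(C)O)C14OCCO4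
F5 | step 6 | (5R,6S,9E,10R)-9-{1-[(tert-butyldiphenylsilyl)oxy]propan-2-ylidene}-1,1-(ethylenedioxy)-10-(hydroxymethyl)-6-methylspiro[4.5]decan-6-ol | C1CC[C@]2([C@H](CO)/C(=C(\C)CO[Si](c3ccccc3)(c3ccccc3)C(C)(C)C)CC[C@]2(C)O)C14OCCO4
F6 | step 6 | (5R,6S,9E,10R)-9-{1-[(tert-butyldiphenylsilyl)oxy]propan-2-ylidene}-1,1-(ethylenedioxy)-6-hydroxy-6-methylspiro[4.5]decane-10-carbaldehyde | C1CC[C@]2([C@H](C=O)/C(=C(\C)CO[Si](c3ccccc3)(c3ccccc3)C(C)(C)C)CC[C@]2(C)O)C14OCCO4
F7 | step 16 | (Z)-enediol from full reduction of 25 | OC/C=C(\CO)[C@@H]1CC[C@]2([C@H](CCCO[Si](c3ccccc3)(c3ccccc3)C(C)(C)C)/C(=C(\C)CO[Si](c3ccccc3)(c3ccccc3)C(C)(C)C)CC[C@]2(C)O)[C@@H]1O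
F8 | step 16 | mono(tert-butyldimethylsilyl) ether of F7 at the less hindered allylic hydroxyl | CC(C)(C)[Si](C)(C)OC/C=C(\CO)[C@@H]1CC[C@]2([C@H](CCCO[Si](c3ccccc3)(c3ccccc3)C(C)(C)C)/C(=C(\C)CO[Si](c3ccccc3)(c3ccccc3)C(C)(C)C)CC[C@]2(C)O)[C@@H]1O
F9 | step 16 | acetate of F8 | CC(C)(C)[Si](C)(C)OC/C=C(\COC(C)=O)[C@@H]1CC[C@]2([C@H](CCCO[Si](c3ccccc3)(c3ccccc3)C(C)(C)C)/C(=C(\C)CO[Si](c3ccccc3)(c3ccccc3)C(C)(C)C)CC[C@]2(C)O)[C@@H]1O
F10 | step 16 | (Z)-allylic alcohol acetate | OC/C=C(\COC(C)=O)[C@@H]1CC[C@]2([C@H](CCCO[Si](c3ccccc3)(c3ccccc3)C(C)(C)C)/C(=C(\C)CO[Si](c3ccccc3)(c3ccccc3)C(C)(C)C)CC[C@]2(C)O)[C@@H]1O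
F11 | step 16 | (Z)-enal acetate | O=C/C=C(\COC(C)=O)[C@@H]1CC[C@]2([C@H](CCCO[Si](c3ccccc3)(c3ccccc3)C(C)(C)C)/C(=C(\C)CO[Si](c3ccccc3)(c3ccccc3)C(C)(C)C)CC[C@]2(C)O)[C@@H]1O
F12 | step 2 | tert-butyl 2-oxocyclopentane-1-carboxylate | O=C1CCCC1C(=O)OC(C)(C)C
F13 | step 2 | quaternary keto ester from alkylation of F12 with 2 (same spatial arrangement at the quaternary centre as in 3) | C1CC[C@](C(=O)OC(C)(C)C)(C/C=C/C(=O)OC)C1=O
F14 | step 2 | dioxolane ketal of F13 | C1CC[C@](C(=O)OC(C)(C)C)(C/C=C/C(=O)OC)C12OCCO2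
F15 | step 2 | carboxylic acid from F14 | C1CC[C@](C(=O)O)(C/C=C/C(=O)OC)C12OCCO2
F16 | step 2 | acid chloride from F15 | C1CC[C@](C(=O)Cl)(C/C=C/C(=O)OC)C12OCCO2
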